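**Retrosynthetic overview**

1. The target comes from aryl desilylation and oxidation of the C4 carbinol of a triol; its tertiary carbinol is made by α-selective addition of an (E)-allylbarium (aryl fragment) to a chair-locked 7-silyloxy-hydrindan-5-one.
2. That ketone comes from a bicyclic enone by CBS reduction, hydroxyl-directed epoxidation, oxidation and SmI2 opening, which relays reagent-controlled chirality into the ring.
3. The enone comes from an intramolecular aldol condensation of a cyclopentane keto aldehyde; this closes the six-membered ring (key step).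
4. The keto aldehyde comes from acylation and retro-Claisen opening of the cyclobutanone made from dichloroketene and 1,2-dimethylcyclopentene ([2+2] sets the cis vicinal quaternary methyls); the acyl donor is a Weinreb amide from γ,γ-dimethylbutyrolactone.
5. The aryl fragment comes from 4-methoxy-2-methylphenol by O-allylation, Claisen rearrangement and cross-metathesis. Ring order: cyclopentane (bought), temporary cyclobutanone, then the six-membered ring by aldol.

Assumption: compounds 2, 3 and 7–13 are racemic (each SMILES shows the enantiomer carried on) and the single enantiomer is secured in step 9; in the fallback resolution the 1-phenylethylamine enantiomer that furnishes the less soluble salt with the (1R,2R)-acid is the one used.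

**Route**

Step 1
Reactants: 1 1,2-dimethylcyclopent-1-ene
Product: 2 rac-(1S,5R)-7,7-dichloro-1,5-dimethylbicyclo[3.2.0]heptan-6-one
Conditions: Cl3CCOCl, activated Zn dust, POCl3, Et2O, reflux
Reagents that add atoms: trichloroacetyl chloride, ClC(Cl)(Cl)C(Cl)=O (source of dichloroketene, ClC(Cl)=C=O)
Why: Ketene–alkene [2+2] cycloaddition is suprafacial on the tetrasubstituted olefin, so both quaternary carbons form with the two methyls cis (racemic).

Step 2
Reactants: 2 rac-(1S,5R)-7,7-dichloro-1,5-dimethylbicyclo[3.2.0]heptan-6-one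
Product: 3 rac-(1R,5R)-1,5-dimethylbicyclo[3.2.0]heptan-6-one
Conditions: Zn dust, AcOH, 70 °C
Reagents that add atoms: none
Why: Reductive dechlorination of the α,α-dichloroketone by zinc leaves the strained ketone and both quaternary centres untouched.

Step 3
Reactants: 4 5,5-dimethyloxolan-2-one (γ,γ-dimethyl-γ-butyrolactone)
Product: 5 4-hydroxy-N-methoxy-N,4-dimethylpentanamide
Conditions: MeNH(OMe)·HCl, iPrMgCl, THF, −20 to 0 °C
Reagents that add atoms: N,O-dimethylhydroxylamine hydrochloride, CNOC.Cl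
Why: Weinreb aminolysis of the lactone by the magnesium amide opens the ring to the hydroxy amide; no stereocentre is involved.

Step 4
Reactants: 5 4-hydroxy-N-methoxy-N,4-dimethylpentanamide
Product: 6 N-methoxy-N,4-dimethyl-4-[(triethylsilyl)oxy]pentanamide
Conditions: TESOTf, 2,6-lutidine, CH2Cl2, −78 to 0 °C
Reagents that add atoms: triethylsilyl trifluoromethanesulfonate, CC[Si](CC)(CC)OS(=O)(=O)C(F)(F)F
Why: Silylation of the tertiary alcohol with the silyl triflate prevents relactonisation and later hemiketal formation.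

Step 5
Reactants: 3 rac-(1R,5R)-1,5-dimethylbicyclo[3.2.0]heptan-6-one; 6 N-methoxy-N,4-dimethyl-4-[(triethylsilyl)oxy]pentanamide
Product: 9 methyl rac-(1R,2R)-1,2-dimethyl-2-{5-methyl-2-oxo-5-[(triethylsilyl)oxy]hexyl}cyclopentane-1-carboxylate, via lithium enolate 7 (not isolated), via acylcyclobutanone 8 (not isolated)
Conditions: LDA (LiN(iPr)2), THF, −78 °C; 6, −78 to 0 °C; then MeOH, NaOMe (0.2 equiv), 0 °C to rt
Reagents that add atoms: methanol, CO
Why: The only enolisable position of 3 (C7) is C-acylated by the Weinreb amide (Claisen-type acylation), and methoxide then cleaves the strained β-diketone at the cyclobutanone carbonyl (retro-Claisen) to the 1,5-keto ester with the cis quaternary centres intact.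

Step 6
Reactants: 9 methyl rac-(1R,2R)-1,2-dimethyl-2-{5-methyl-2-oxo-5-[(triethylsilyl)oxy]hexyl}cyclopentane-1-carboxylate
Product: 10 rac-1-[(1R,2R)-2-(hydroxymethyl)-1,2-dimethylcyclopentyl]-5-methyl-5-[(triethylsilyl)oxy]hexan-2-ol (both C2 epimers)
Conditions: LiAlH4, THF, 0 °C to rt
Reagents that add atoms: none
Why: Hydride reduction of ester and ketone gives the diol (the new carbinol centre is destroyed in the next step), so one oxidation can deliver the keto aldehyde.

Step 7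
Reactants: 10 rac-1-[(1R,2R)-2-(hydroxymethyl)-1,2-dimethylcyclopentyl]-5-methyl-5-[(triethylsilyl)oxy]hexan-2-ol
Product: 11 rac-(1R,2R)-1,2-dimethyl-2-{5-methyl-2-oxo-5-[(triethylsilyl)oxy]hexyl}cyclopentane-1-carbaldehyde
Conditions: (COCl)2, DMSO, CH2Cl2, −78 °C; Et3N, −78 °C to rt
Reagents that add atoms: none
Why: Swern oxidation activates both hydroxyls at −78 °C before base is added, so no lactol forms that could be over-oxidised to a lactone; the aldehyde has no α-hydrogen.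

Step 8
Reactants: 11 rac-(1R,2R)-1,2-dimethyl-2-{5-methyl-2-oxo-5-[(triethylsilyl)oxy]hexyl}cyclopentane-1-carbaldehyde
Product: 13 rac-(3aR,7aS)-3a,7a-dimethyl-6-{2-methyl-2-[(triethylsilyl)oxy]propyl}-1,2,3,3a,4,7a-hexahydro-5H-inden-5-one, via aldol adduct 12 (not isolated)
Conditions: NaOMe (0.3 equiv), MeOH, rt to 50 °C
Reagents that add atoms: none
Why: Intramolecular aldol condensation closes the six-membered ring: the aldehyde is non-enolisable and only the C3′ enolate of the ketone reaches it through a six-membered transition state (the C1′ enolate would give a cyclobutanol), and E1cB dehydration removes the two aldol stereocentres.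

Step 9
Reactants: 13 rac-(3aR,7aS)-3a,7a-dimethyl-6-{2-methyl-2-[(triethylsilyl)oxy]propyl}-1,2,3,3a,4,7a-hexahydro-5H-inden-5-one
Product: 14 (3aR,5S,7aS)-3a,7a-dimethyl-6-{2-methyl-2-[(triethylsilyl)oxy]propyl}-2,3,3a,4,5,7a-hexahydro-1H-inden-5-ol
Conditions: (R)-2-methyl-CBS-oxazaborolidine (0.2 equiv), catecholborane, toluene, −78 °C; then chromatographic separation of the two diastereomeric alcohols
Reagents that add atoms: none
Why: Corey–Bakshi–Shibata reduction is reagent-controlled (α-substituted alkenyl arm large, CH2 arm small) and gives the (5S) carbinol from both enantiomers of the enone, whose two faces differ only by angular methyl versus ring CH2, so the racemate becomes two separable diastereomers and the one with OH trans to the angular methyls is the single (3aR,7aS) enantiomer (at most 50%).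

Step 10
Reactants: 14 (3aR,5S,7aS)-3a,7a-dimethyl-6-{2-methyl-2-[(triethylsilyl)oxy]propyl}-2,3,3a,4,5,7a-hexahydro-1H-inden-5-ol
Product: 15 (3aR,5S,6S,7R,7aR)-6,7-epoxy-3a,7a-dimethyl-6-{2-methyl-2-[(triethylsilyl)oxy]propyl}octahydro-1H-inden-5-ol
Conditions: VO(acac)2 (5 mol%), t-BuOOH, CH2Cl2, 0 °C to rt
Reagents that add atoms: tert-butyl hydroperoxide, CC(C)(C)OO
Why: Vanadium-catalysed hydroxyl-directed epoxidation delivers oxygen syn to the allylic OH, fixing C6 and C7 on the face trans to the angular methyls.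

Step 11
Reactants: 15 (3aR,5S,6S,7R,7aR)-6,7-epoxy-3a,7a-dimethyl-6-{2-methyl-2-[(triethylsilyl)oxy]propyl}octahydro-1H-inden-5-ol
Product: 16 (3aR,6R,7R,7aR)-6,7-epoxy-3a,7a-dimethyl-6-{2-methyl-2-[(triethylsilyl)oxy]propyl}octahydro-5H-inden-5-one
Conditions: Dess–Martin periodinane, NaHCO3, CH2Cl2, 0 °C to rt
Reagents that add atoms: none
Why: Dess–Martin oxidation of the secondary alcohol gives the α,β-epoxy ketone without touching the epoxide or the silyl ether.

Step 12
Reactants: 16 (3aR,6R,7R,7aR)-6,7-epoxy-3a,7a-dimethyl-6-{2-methyl-2-[(triethylsilyl)oxy]propyl}octahydro-5H-inden-5-one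
Product: 18 (3aR,6S,7S,7aR)-7-hydroxy-3a,7a-dimethyl-6-{2-methyl-2-[(triethylsilyl)oxy]propyl}octahydro-5H-inden-5-one, via C6-epimeric hydroxy ketone 17 (not isolated)
Conditions: SmI2 (2.5 equiv), THF/MeOH, −78 °C; then DBU (0.1 equiv), CH2Cl2, 0 °C to rt
Reagents that add atoms: none
Why: SmI2 reduction of the α,β-epoxy ketone cleaves only the Cα–O bond, so the C7 oxygen keeps its configuration, and the epimerisable C6 is equilibrated by DBU to the trans isomer with both groups equatorial.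

Step 13
Reactants: 18 (3aR,6S,7S,7aR)-7-hydroxy-3a,7a-dimethyl-6-{2-methyl-2-[(triethylsilyl)oxy]propyl}octahydro-5H-inden-5-one
Product: 19 (3aR,6S,7S,7aR)-3a,7a-dimethyl-6-{2-methyl-2-[(triethylsilyl)oxy]propyl}-7-[(triethylsilyl)oxy]octahydro-5H-inden-5-one
Conditions: TESCl, imidazole, DMAP (cat.), DMF, rt
Reagents that add atoms: chlorotriethylsilane, CC[Si](Cl)(CC)CC
Why: Silylation under non-enolising conditions protects the β-hydroxyl; the equatorial C7 silyloxy group and equatorial C6 chain lock the chair in which the C3a methyl is axial.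

Step 14
Reactants: 20 4-methoxy-2-methylphenol
Product: 21 1-methoxy-3-methyl-4-(prop-2-en-1-yloxy)benzene
Conditions: allyl bromide, K2CO3, acetone, reflux
Reagents that add atoms: allyl bromide, BrCC=C
Why: Williamson O-allylation of the phenoxide.

Step 15
Reactants: 21 1-methoxy-3-methyl-4-(prop-2-en-1-yloxy)benzene
Product: 22 4-methoxy-2-methyl-6-(prop-2-en-1-yl)phenol
Conditions: N,N-diethylaniline, 190 °C
Reagents that add atoms: none
Why: Aromatic Claisen rearrangement ([3,3]) can end only at the single free ortho position, since the other ortho carbon carries methyl and the para carbon methoxy.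

Step 16
Reactants: 22 4-methoxy-2-methyl-6-(prop-2-en-1-yl)phenol
Product: 23 tert-butyl[4-methoxy-2-methyl-6-(prop-2-en-1-yl)phenoxy]dimethylsilane
Conditions: TBSCl, imidazole, DMF, 40 °C
Reagents that add atoms: tert-butyldimethylsilyl chloride, CC(C)(C)[Si](C)(C)Cl
Why: The aryl silyl ether survives the organobarium step, mild acid and Dess–Martin oxidation, and is removed last by buffered fluoride.

Step 17
Reactants: 23 tert-butyl[4-methoxy-2-methyl-6-(prop-2-en-1-yl)phenoxy]dimethylsilane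
Product: 24 (2E)-4-{2-[(tert-butyldimethylsilyl)oxy]-5-methoxy-3-methylphenyl}-2-methylbut-2-enal
Conditions: methacrolein (5 equiv), second-generation Hoveyda–Grubbs catalyst (5 mol%), CH2Cl2, 40 °C
Reagents that add atoms: methacrolein, CC(=C)C=O
Why: Olefin cross-metathesis of the terminal alkene with methacrolein gives the trisubstituted enal as the thermodynamically favoured E isomer, which sets the side-chain double-bond geometry.

Step 18
Reactants: 24 (2E)-4-{2-[(tert-butyldimethylsilyl)oxy]-5-methoxy-3-methylphenyl}-2-methylbut-2-enal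
Product: 25 (2E)-4-{2-[(tert-butyldimethylsilyl)oxy]-5-methoxy-3-methylphenyl}-2-methylbut-2-en-1-ol
Conditions: NaBH4, CeCl3·7H2O, MeOH, 0 °C
Reagents that add atoms: none
Why: Luche reduction gives clean 1,2-reduction of the enal without moving the double bond.

Step 19
Reactants: 25 (2E)-4-{2-[(tert-butyldimethylsilyl)oxy]-5-methoxy-3-methylphenyl}-2-methylbut-2-en-1-ol
Product: 27 tert-butyl{2-[(2E)-4-chloro-3-methylbut-2-en-1-yl]-4-methoxy-6-methylphenoxy}dimethylsilane, via allylic mesylate 26 (not isolated)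
Conditions: MsCl, s-collidine, LiCl, DMF, 0 °C
Reagents that add atoms: lithium chloride, [Li+].[Cl-]
Why: Mesylation followed by SN2 displacement with chloride gives the primary allylic chloride without allylic transposition or loss of E geometry.

Step 20
Reactants: 27 tert-butyl{2-[(2E)-4-chloro-3-methylbut-2-en-1-yl]-4-methoxy-6-methylphenoxy}dimethylsilane; 19 (3aR,6S,7S,7aR)-3a,7a-dimethyl-6-{2-methyl-2-[(triethylsilyl)oxy]propyl}-7-[(triethylsilyl)oxy]octahydro-5H-inden-5-one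
Product: 29 (3aR,5R,6S,7S,7aR)-5-[(2E)-4-{2-[(tert-butyldimethylsilyl)oxy]-5-methoxy-3-methylphenyl}-2-methylbut-2-en-1-yl]-3a,7a-dimethyl-6-{2-methyl-2-[(triethylsilyl)oxy]propyl}-7-[(triethylsilyl)oxy]octahydro-1H-inden-5-ol, via allylbarium chloride 28 (not isolated)
Conditions: BaI2, lithium biphenylide (LiC12H10, 2 equiv), THF, rt; 27, −78 °C; then 19, −78 °C; aq. NH4Cl
Reagents that add atoms: none
Why: Yamamoto-type allylbarium reagents add to ketones at the α-carbon with retention of the E geometry, and in the locked chair the axial C3a methyl blocks axial attack, so the nucleophile enters equatorially and gives the axial (5R) tertiary alcohol cis to the angular methyls.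

Step 21
Reactants: 29 (3aR,5R,6S,7S,7aR)-5-[(2E)-4-{2-[(tert-butyldimethylsilyl)oxy]-5-methoxy-3-methylphenyl}-2-methylbut-2-en-1-yl]-3a,7a-dimethyl-6-{2-methyl-2-[(triethylsilyl)oxy]propyl}-7-[(triethylsilyl)oxy]octahydro-1H-inden-5-ol
Product: 30 (3aR,4S,5S,6R,7aR)-6-[(2E)-4-{2-[(tert-butyldimethylsilyl)oxy]-5-methoxy-3-methylphenyl}-2-methylbut-2-en-1-yl]-5-(2-hydroxy-2-methylpropyl)-3a,7a-dimethyloctahydro-1H-indene-4,6-diol
Conditions: CSA (0.2 equiv), MeOH/CH2Cl2, 0 °C to rt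
Reagents that add atoms: none
Why: Mild acid methanolysis removes both alkyl triethylsilyl ethers while the aryl tert-butyldimethylsilyl ether, the tertiary alcohols and the olefin survive.

Step 22
Reactants: 30 (3aR,4S,5S,6R,7aR)-6-[(2E)-4-{2-[(tert-butyldimethylsilyl)oxy]-5-methoxy-3-methylphenyl}-2-methylbut-2-en-1-yl]-5-(2-hydroxy-2-methylpropyl)-3a,7a-dimethyloctahydro-1H-indene-4,6-diol
Product: 31 (3aR,5R,6R,7aR)-6-[(2E)-4-{2-[(tert-butyldimethylsilyl)oxy]-5-methoxy-3-methylphenyl}-2-methylbut-2-en-1-yl]-6-hydroxy-5-(2-hydroxy-2-methylpropyl)-3a,7a-dimethyloctahydro-4H-inden-4-one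
Conditions: Dess–Martin periodinane, NaHCO3, CH2Cl2, 0 °C
Reagents that add atoms: none
Why: Only the secondary C4 alcohol can be oxidised (the other two are tertiary and the phenol is still silylated), giving the β-hydroxy ketone with C5 already in its stable equatorial configuration.

Step 23
Reactants: 31 (3aR,5R,6R,7aR)-6-[(2E)-4-{2-[(tert-butyldimethylsilyl)oxy]-5-methoxy-3-methylphenyl}-2-methylbut-2-en-1-yl]-6-hydroxy-5-(2-hydroxy-2-methylpropyl)-3a,7a-dimethyloctahydro-4H-inden-4-one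
Product: 32 (3aR,5R,6R,7aR)-6-hydroxy-6-[(2E)-4-(2-hydroxy-5-methoxy-3-methylphenyl)-2-methylbut-2-en-1-yl]-5-(2-hydroxy-2-methylpropyl)-3a,7a-dimethyloctahydro-4H-inden-4-one (CNP0190381.3)
Conditions: TBAF, AcOH (1:1), THF, 0 °C
Reagents that add atoms: none
Why: Acetic-acid-buffered fluoride cleaves the aryl silyl ether under near-neutral conditions, so the tertiary β-hydroxy ketone neither undergoes retro-aldol nor dehydrates.

**Compound list**

1 | 1,2-dimethylcyclopent-1-ene | CC1=C(C)CCC1 | starting material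
2 | rac-(1S,5R)-7,7-dichloro-1,5-dimethylbicyclo[3.2.0]heptan-6-one | O=C1C(Cl)(Cl)[C@@]2(C)CCC[C@@]12C | intermediate
3 | rac-(1R,5R)-1,5-dimethylbicyclo[3.2.0]heptan-6-one | O=C1C[C@@]2(C)CCC[C@@]12C | intermediate
4 | 5,5-dimethyloxolan-2-one | CC1(C)CCC(=O)O1 | starting material
5 | 4-hydroxy-N-methoxy-N,4-dimethylpentanamide | CON(C)C(=O)CCC(C)(C)O | intermediate
6 | N-methoxy-N,4-dimethyl-4-[(triethylsilyl)oxy]pentanamide | CON(C)C(=O)CCC(C)(C)O[Si](CC)(CC)CC | intermediate
7 | lithium C6–C7 enolate of 3 (racemic, not isolated) | [Li]OC1=C[C@@]2(C)CCC[C@@]12C | intermediate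
8 | 1,5-dimethyl-7-{4-methyl-4-[(triethylsilyl)oxy]pentanoyl}bicyclo[3.2.0]heptan-6-one (racemic, C7 epimers, not isolated) | CC[Si](CC)(CC)OC(C)(C)CCC(=O)C1[C@@]2(C)CCC[C@@]2(C)C1=O | intermediate
9 | methyl rac-(1R,2R)-1,2-dimethyl-2-{5-methyl-2-oxo-5-[(triethylsilyl)oxy]hexyl}cyclopentane-1-carboxylate | CC[Si](CC)(CC)OC(C)(C)CCC(=O)C[C@@]1(C)CCC[C@@]1(C)C(=O)OC | intermediate
10 | rac-1-[(1R,2R)-2-(hydroxymethyl)-1,2-dimethylcyclopentyl]-5-methyl-5-[(triethylsilyl)oxy]hexan-2-ol (both C2 epimers) | CC[Si](CC)(CC)OC(C)(C)CCC(O)C[C@@]1(C)CCC[C@@]1(C)CO | intermediate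
11 | rac-(1R,2R)-1,2-dimethyl-2-{5-methyl-2-oxo-5-[(triethylsilyl)oxy]hexyl}cyclopentane-1-carbaldehyde | CC[Si](CC)(CC)OC(C)(C)CCC(=O)C[C@@]1(C)CCC[C@@]1(C)C=O | intermediate
12 | 7-hydroxy-3a,7a-dimethyl-6-{2-methyl-2-[(triethylsilyl)oxy]propyl}octahydro-5H-inden-5-one (racemic, cis-fused, C6/C7 epimers, not isolated) | O=C1C[C@@]2(C)CCC[C@@]2(C)C(O)C1CC(C)(C)O[Si](CC)(CC)CC | intermediate
13 | rac-(3aR,7aS)-3a,7a-dimethyl-6-{2-methyl-2-[(triethylsilyl)oxy]propyl}-1,2,3,3a,4,7a-hexahydro-5H-inden-5-one | O=C1C[C@@]2(C)CCC[C@@]2(C)C=C1CC(C)(C)O[Si](CC)(CC)CC | intermediate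
14 | (3aR,5S,7aS)-3a,7a-dimethyl-6-{2-methyl-2-[(triethylsilyl)oxy]propyl}-2,3,3a,4,5,7a-hexahydro-1H-inden-5-ol | O[C@H]1C[C@@]2(C)CCC[C@@]2(C)C=C1CC(C)(C)O[Si](CC)(CC)CC | intermediate
15 | (3aR,5S,6S,7R,7aR)-6,7-epoxy-3a,7a-dimethyl-6-{2-methyl-2-[(triethylsilyl)oxy]propyl}octahydro-1H-inden-5-ol | O[C@H]1C[C@@]2(C)CCC[C@@]2(C)[C@H]3O[C@@]13CC(C)(C)O[Si](CC)(CC)CC | intermediate
16 | (3aR,6R,7R,7aR)-6,7-epoxy-3a,7a-dimethyl-6-{2-methyl-2-[(triethylsilyl)oxy]propyl}octahydro-5H-inden-5-one | O=C1C[C@@]2(C)CCC[C@@]2(C)[C@H]3O[C@@]13CC(C)(C)O[Si](CC)(CC)CC | intermediate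
17 | (3aR,7S,7aR)-7-hydroxy-3a,7a-dimethyl-6-{2-methyl-2-[(triethylsilyl)oxy]propyl}octahydro-5H-inden-5-one, C6 epimer mixture (not isolated) | O=C1C[C@@]2(C)CCC[C@@]2(C)[C@@H](O)C1CC(C)(C)O[Si](CC)(CC)CC | intermediate
18 | (3aR,6S,7S,7aR)-7-hydroxy-3a,7a-dimethyl-6-{2-methyl-2-[(triethylsilyl)oxy]propyl}octahydro-5H-inden-5-one | O=C1C[C@@]2(C)CCC[C@@]2(C)[C@@H](O)[C@@H]1CC(C)(C)O[Si](CC)(CC)CC | intermediate
19 | (3aR,6S,7S,7aR)-3a,7a-dimethyl-6-{2-methyl-2-[(triethylsilyl)oxy]propyl}-7-[(triethylsilyl)oxy]octahydro-5H-inden-5-one | O=C1C[C@@]2(C)CCC[C@@]2(C)[C@@H](O[Si](CC)(CC)CC)[C@@H]1CC(C)(C)O[Si](CC)(CC)CC | intermediate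
20 | 4-methoxy-2-methylphenol | COc1ccc(O)c(C)c1 | starting material
21 | 1-methoxy-3-methyl-4-(prop-2-en-1-yloxy)benzene | COc1ccc(OCC=C)c(C)c1 | intermediate
22 | 4-methoxy-2-methyl-6-(prop-2-en-1-yl)phenol | COc1cc(C)c(O)c(CC=C)c1 | intermediate
23 | tert-butyl[4-methoxy-2-methyl-6-(prop-2-en-1-yl)phenoxy]dimethylsilane | COc1cc(C)c(O[Si](C)(C)C(C)(C)C)c(CC=C)c1 | intermediate
24 | (2E)-4-{2-[(tert-butyldimethylsilyl)oxy]-5-methoxy-3-methylphenyl}-2-methylbut-2-enal | COc1cc(C)c(O[Si](C)(C)C(C)(C)C)c(C/C=C(\C)C=O)c1 | intermediate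
25 | (2E)-4-{2-[(tert-butyldimethylsilyl)oxy]-5-methoxy-3-methylphenyl}-2-methylbut-2-en-1-ol | COc1cc(C)c(O[Si](C)(C)C(C)(C)C)c(C/C=C(\C)CO)c1 | intermediate
26 | (2E)-4-{2-[(tert-butyldimethylsilyl)oxy]-5-methoxy-3-methylphenyl}-2-methylbut-2-en-1-yl methanesulfonate (not isolated) | COc1cc(C)c(O[Si](C)(C)C(C)(C)C)c(C/C=C(\C)COS(C)(=O)=O)c1 | intermediate
27 | tert-butyl{2-[(2E)-4-chloro-3-methylbut-2-en-1-yl]-4-methoxy-6-methylphenoxy}dimethylsilane | COc1cc(C)c(O[Si](C)(C)C(C)(C)C)c(C/C=C(\C)CCl)c1 | intermediate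
28 | {(2E)-4-{2-[(tert-butyldimethylsilyl)oxy]-5-methoxy-3-methylphenyl}-2-methylbut-2-en-1-yl}barium chloride (not isolated) | COc1cc(C)c(O[Si](C)(C)C(C)(C)C)c(C/C=C(\C)C[Ba]Cl)c1 | intermediate
29 | (3aR,5R,6S,7S,7aR)-5-[(2E)-4-{2-[(tert-butyldimethylsilyl)oxy]-5-methoxy-3-methylphenyl}-2-methylbut-2-en-1-yl]-3a,7a-dimethyl-6-{2-methyl-2-[(triethylsilyl)oxy]propyl}-7-[(triethylsilyl)oxy]octahydro-1H-inden-5-ol | COc1cc(C)c(O[Si](C)(C)C(C)(C)C)c(C/C=C(\C)C[C@@]2(O)C[C@@]3(C)CCC[C@@]3(C)[C@@H](O[Si](CC)(CC)CC)[C@@H]2CC(C)(C)O[Si](CC)(CC)CC)c1 | intermediate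
30 | (3aR,4S,5S,6R,7aR)-6-[(2E)-4-{2-[(tert-butyldimethylsilyl)oxy]-5-methoxy-3-methylphenyl}-2-methylbut-2-en-1-yl]-5-(2-hydroxy-2-methylpropyl)-3a,7a-dimethyloctahydro-1H-indene-4,6-diol | COc1cc(C)c(O[Si](C)(C)C(C)(C)C)c(C/C=C(\C)C[C@@]2(O)C[C@@]3(C)CCC[C@@]3(C)[C@@H](O)[C@@H]2CC(C)(C)O)c1 | intermediate
31 | (3aR,5R,6R,7aR)-6-[(2E)-4-{2-[(tert-butyldimethylsilyl)oxy]-5-methoxy-3-methylphenyl}-2-methylbut-2-en-1-yl]-6-hydroxy-5-(2-hydroxy-2-methylpropyl)-3a,7a-dimethyloctahydro-4H-inden-4-one | COc1cc(C)c(O[Si](C)(C)C(C)(C)C)c(C/C=C(\C)C[C@@]2(O)C[C@@]3(C)CCC[C@@]3(C)C(=O)[C@@H]2CC(C)(C)O)c1 | intermediate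
32 | (3aR,5R,6R,7aR)-6-hydroxy-6-[(2E)-4-(2-hydroxy-5-methoxy-3-methylphenyl)-2-methylbut-2-en-1-yl]-5-(2-hydroxy-2-methylpropyl)-3a,7a-dimethyloctahydro-4H-inden-4-one | COc1cc(C)c(O)c(C/C=C(\C)C[C@@]2(O)C[C@@]3(C)CCC[C@@]3(C)C(=O)[C@@H]2CC(C)(C)O)c1 | target

**Step count and risks**

Total step count: 23.
Longest linear sequence: 15 steps (steps 1, 2, 5–13, 20–23 from alkene 1; the same count from lactone 4 through steps 3–13 and 20–23). The aryl branch is 6 steps (14–19). 15/23 = 0.65.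

Three steps most likely to fail:

Step 5 (acylation of the hindered cyclobutanone enolate by a Weinreb amide, then regioselective retro-Claisen). The fallback builds the 1,5-dicarbonyl photochemically instead; it sets out from 1 and 6 and comes back at 11, bypassing steps 1, 2 and 5–7. Weinreb amide 6 with MeMgBr gives the methyl ketone 5-methyl-5-[(triethylsilyl)oxy]hexan-2-one F1. Kinetic formylation at the methyl group (LDA, then 2,2,2-trifluoroethyl formate) gives the hydrogen-bonded enol (1Z)-1-hydroxy-6-methyl-6-[(triethylsilyl)oxy]hept-1-en-3-one F2. Irradiation of F2 with alkene 1 (350 nm, MeCN) is a De Mayo reaction: the [2+2] photoadduct rac-1-(7-hydroxy-1,5-dimethylbicyclo[3.2.0]heptan-6-yl)-4-methyl-4-[(triethylsilyl)oxy]pentan-1-one F3 is not isolated and opens by retro-aldol to racemic keto aldehyde 11, again with cis methyls.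

Step 9 (reagent control on a racemate and separation of two diastereomers that differ only in which face carries methyls versus ring CH2). The fallback resolves before ring closure; it sets out from 8 and comes back at 10. Acylcyclobutanone 8 is opened with aqueous NaOH instead of NaOMe to the racemic keto acid rac-(1R,2R)-1,2-dimethyl-2-{5-methyl-2-oxo-5-[(triethylsilyl)oxy]hexyl}cyclopentane-1-carboxylic acid F4. Crystallisation with 1-phenylethylamine, as the enantiomer that leads to the (1R,2R) series, gives the salt 1-phenylethylammonium (1R,2R)-1,2-dimethyl-2-{5-methyl-2-oxo-5-[(triethylsilyl)oxy]hexyl}cyclopentane-1-carboxylate F5. Citric acid liberates the enantiopure acid (1R,2R)-1,2-dimethyl-2-{5-methyl-2-oxo-5-[(triethylsilyl)oxy]hexyl}cyclopentane-1-carboxylic acid F6, which LiAlH4 reduces to diol 10 as a single enantiomer. Steps 7 and 8 then give enantiopure 13, and step 9 becomes a plain diastereoselective reduction with no pseudo-enantiomer to remove.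

Step 20 (α- versus γ-selectivity and facial selectivity of the allylbarium on a hindered ketone). The fallback assembles the side chain in two bonds; it sets out from 19 (benzyl partner from 20) and comes back at 29.
- Propargylmagnesium bromide (Et2O, −78 °C) adds equatorially to 19 under the same chair lock and gives the homopropargylic alcohol (3aR,5R,6S,7S,7aR)-3a,7a-dimethyl-6-{2-methyl-2-[(triethylsilyl)oxy]propyl}-5-(prop-2-yn-1-yl)-7-[(triethylsilyl)oxy]octahydro-1H-inden-5-ol F7.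
- Phenol 20 is ortho-formylated (MgCl2, Et3N, paraformaldehyde) to 2-hydroxy-5-methoxy-3-methylbenzaldehyde F8, silylated (TBSCl, imidazole) to 2-[(tert-butyldimethylsilyl)oxy]-5-methoxy-3-methylbenzaldehyde F9, reduced (NaBH4) to {2-[(tert-butyldimethylsilyl)oxy]-5-methoxy-3-methylphenyl}methanol F10 and chlorinated (MsCl, LiCl, s-collidine) to tert-butyl[2-(chloromethyl)-4-methoxy-6-methylphenoxy]dimethylsilane F11.
- Zirconium-catalysed syn carboalumination of F7 (AlMe3, Cp2ZrCl2, CH2Cl2) gives the (E)-alkenylalane dimethyl{(1E)-3-[(3aR,5S,6S,7S,7aR)-5-hydroxy-3a,7a-dimethyl-6-{2-methyl-2-[(triethylsilyl)oxy]propyl}-7-[(triethylsilyl)oxy]octahydro-1H-inden-5-yl]-2-methylprop-1-en-1-yl}alane F12 (not isolated; the hydroxyl is held as its aluminium alkoxide). Pd(PPh3)4-catalysed coupling of F12 with F11 gives 29 with the E geometry fixed by the syn addition.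

**Further compounds**

F1 | step 5 | 5-methyl-5-[(triethylsilyl)oxy]hexan-2-one | CC(=O)CCC(C)(C)O[Si](CC)(CC)CC
F2 | step 5 | (1Z)-1-hydroxy-6-methyl-6-[(triethylsilyl)oxy]hept-1-en-3-one | O/C=C\C(=O)CCC(C)(C)O[Si](CC)(CC)CC
F3 | step 5 | rac-1-(7-hydroxy-1,5-dimethylbicyclo[3.2.0]heptan-6-yl)-4-methyl-4-[(triethylsilyl)oxy]pentan-1-one | OC1C(C(=O)CCC(C)(C)O[Si](CC)(CC)CC)[C@@]2(C)CCC[C@@]12C
F4 | step 9 | rac-(1R,2R)-1,2-dimethyl-2-{5-methyl-2-oxo-5-[(triethylsilyl)oxy]hexyl}cyclopentane-1-carboxylic acid | CC[Si](CC)(CC)OC(C)(C)CCC(=O)C[C@@]1(C)CCC[C@@]1(C)C(O)=O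
F5 | step 9 | 1-phenylethylammonium (1R,2R)-1,2-dimethyl-2-{5-methyl-2-oxo-5-[(triethylsilyl)oxy]hexyl}cyclopentane-1-carboxylate (the structure does not show the hand of the amine) | CC[Si](CC)(CC)OC(C)(C)CCC(=O)C[C@@]1(C)CCC[C@@]1(C)C([O-])=O.CC([NH3+])c1ccccc1
F6 | step 9 | (1R,2R)-1,2-dimethyl-2-{5-methyl-2-oxo-5-[(triethylsilyl)oxy]hexyl}cyclopentane-1-carboxylic acid (single enantiomer) | CC[Si](CC)(CC)OC(C)(C)CCC(=O)C[C@@]1(C)CCC[C@@]1(C)C(O)=O
F7 | step 20 | (3aR,5R,6S,7S,7aR)-3a,7a-dimethyl-6-{2-methyl-2-[(triethylsilyl)oxy]propyl}-5-(prop-2-yn-1-yl)-7-[(triethylsilyl)oxy]octahydro-1H-inden-5-ol | C#CC[C@@]1(O)C[C@@]2(C)CCC[C@@]2(C)[C@@H](O[Si](CC)(CC)CC)[C@@H]1CC(C)(C)O[Si](CC)(CC)CC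
F8 | step 20 | 2-hydroxy-5-methoxy-3-methylbenzaldehyde | COc1cc(C)c(O)c(C=O)c1
F9 | step 20 | 2-[(tert-butyldimethylsilyl)oxy]-5-methoxy-3-methylbenzaldehyde | COc1cc(C)c(O[Si](C)(C)C(C)(C)C)c(C=O)c1
F10 | step 20 | {2-[(tert-butyldimethylsilyl)oxy]-5-methoxy-3-methylphenyl}methanol | COc1cc(C)c(O[Si](C)(C)C(C)(C)C)c(CO)c1
F11 | step 20 | tert-butyl[2-(chloromethyl)-4-methoxy-6-methylphenoxy]dimethylsilane | COc1cc(C)c(O[Si](C)(C)C(C)(C)C)c(CCl)c1
F12 | step 20 | dimethyl{(1E)-3-[(3aR,5S,6S,7S,7aR)-5-hydroxy-3a,7a-dimethyl-6-{2-methyl-2-[(triethylsilyl)oxy]propyl}-7-[(triethylsilyl)oxy]octahydro-1H-inden-5-yl]-2-methylprop-1-en-1-yl}alane | C[Al](C)/C=C(\C)C[C@@]1(O)C[C@@]2(C)CCC[C@@]2(C)[C@@H](O[Si](CC)(CC)CC)[C@@H]1CC(C)(C)O[Si](CC)(CC)CC
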